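All runs are calculated with made-up constants; scatter was added.

Read the noon flask near 10.0 h, where it shows 62% target: that is my quick number, and here is how it stands against your forecast.

| flask | starting material | enzyme | remark | time |
|---|---|---|---|---|
| noon | 10 mM | 6.7 µM | the very flask that is asked about, followed so far |  |
| dawn | 10 mM | 3.4 µM | run made earlier |  |
| flask | 10 mM | 6.7 µM |  | 10 d |

noon run (percent of the starting material charged)

| time / h | target / % | starting material / % |
|---|---|---|
| 2.00 | 46 | 52 |
| 5.00 | 59 | 36 |
| 10.0 | 62 | 28 |
| 20.0 | 58 | 27 |
| 50.0 | 44 | 27 |

dawn run (percent of the starting material charged)

| time / d | target / % | starting material / % |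
|---|---|---|
| 0.104 | 39 | 58 |
| 0.333 | 46 | 47 |
| 1.04 | 45 | 44 |
| 3.00 | 36 | 42 |
| 10.0 | 31 | 37 |

(readings scatter by 2 percentage points)

* time up to 10 d at which target stands highest
* the amount of target, in percent of the starting material charged, at that time
* the first time at which target reaches 31%, in the same percent

- what was read earlier has a scatter of 2 percentage points, one standard deviation

Start from the enzyme's balance, since enzyme is the smallest charge, at 0.0670% of the starting material in the noon flask. My assumption is that enzyme dies at a steady pace and that its work slows as the ratio of converted to remaining starting material grows. Integrate that, and the logarithm of the inverse of the fraction left, minus the fraction converted, equals the enzyme-to-charge ratio times a constant. Call that constant the reach.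

The last three noon readings average 27.3% left, so the reach is 851. The last three dawn readings average 41.0% left, which gives 887. The two lie close, so use the rule.

The reach says where conversion stops, not when target peaks, so the peak time stays my reading. Your forecast gives 0.39 d, 62.5% and 0.7 h, on the ground that “the conversion step stops early, through enzyme death or inhibition”.

The flask gives 0.366 d, 61.3% and 0.687 h, and your forecast holds on all three.

    starting material + enzyme → target + enzyme, rate k1*[starting material]*[enzyme]/(1 + ([starting material]/Km1) + ([target]/Kp1)) (30.9 mM, 0.458 mM, k = 7100 M⁻¹ min⁻¹)
    enzyme → spent catalyst (k = 0.00333 min⁻¹)
    target ⇌ isomer of the product (K = 0.759, k = 3.43 × 10⁻⁴ min⁻¹)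

The flask ends with 25% starting material left, which puts the reach at 936. Inhibition by target is the largest single effect on the flask's peak, not the whole of it: strike the target term from the rate law and the peak goes from 61.3% to 95.7%. Enzyme death is a further part: strike it instead and the peak stands at 77.7%, a shift of 16 percentage points, less than the 34 points from the target term.

Charge 4.0 mM of starting material with the same enzyme, and the noon reach gives an index of 1.43, so 9.66% left. That neighbour ends at 9.3%.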